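**Retrosynthetic overview**

1. Ring atoms carry the target numbering: C1 (C=O), C2 (isovaleryl), C3 (enol C–OH), C4 (OH, 4-methylpent-3-enoyl), C5 (OH, prenyl). The bond from the side-chain carbonyl carbon to C4 is made by γ-C-acylation of the dianion of a ketal-bridged 5-prenylcyclopentane-1,3-dione with the Weinreb amide of 4-methylpent-3-enoic acid.
2. Enabling feature: the two cis hydroxyl oxygens on the adjacent ring carbons C4 and C5 are tied as a 2,2-dimethyl-1,3-dioxolane fused to the cyclopentane ring. A 5/5 fusion can only be cis, so the acyl group must enter C4 on the face of the C5 prenyl group. The same ring keeps the C5–O bond near the nodal plane of the C4 enolate (no β-elimination). C5 is quaternary, so C4 is the only γ-site next to the C3 carbonyl.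
3. Stereochemical relay: the purchased C4–H centre sets quaternary C5 (step 1). C4 is then erased in the dianion and rewritten from C5 (key step). The precursor is a C13 bicycle with one controlling stereocentre.
4. After the key step only the C2 isovaleryl group (O-to-C acyl transfer) and ketal hydrolysis remain. Before it: α′-prenylation of a chiral-pool enone, enone epoxidation, Pd(0) isomerisation to the 1,3-dione.
5. Ring order: the cyclopentene ring and its temporary dioxolane arrive together in compound 1; an oxirane is closed in step 2 and opened in step 3; the dioxolane is opened in the last step.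

Key step: step 5

Remark: enone 1 is taken as a catalogue chiral-pool compound (both enantiomers are sold); diones 6 and 12 are drawn as diketones although they should exist largely as enols.

**Step 1**
Reactants: 1 (3aS,6aS)-2,2-dimethyl-3a,6a-dihydro-4H-cyclopenta[d][1,3]dioxol-4-one; 2 prenyl bromide
Product: 4 (3aS,6aS)-2,2-dimethyl-3a-(3-methylbut-2-en-1-yl)-3a,6a-dihydro-4H-cyclopenta[d][1,3]dioxol-4-one, via lithium enolate 3 (not isolated)
Conditions: LDA (1.05 equiv), THF, −78 °C; then 2 (1.5 equiv), DMPU, −78 → −40 °C
Reagents that add atoms: none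
Why: Kinetic α′-deprotonation of the enone and SN2 alkylation of the cross-conjugated lithium enolate (ketone enolate alkylation) should make C5 quaternary; the prenyl group can only replace the hydrogen with retention because the 5/5 fusion must stay cis, so C5 is set by C4, and loss of the C4 oxygen is held back because it would give a cyclopentadienone.

**Step 2**
Reactants: 4 prenyl enone
Product: 5 epoxy ketone (2,3-epoxide of 4 in target numbering, oxirane oxygen on the face opposite to the dioxolane and cis to the prenyl group)
Conditions: t-BuOOH (decane), Triton B (cat.), THF, 0 °C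
Reagents that add atoms: tert-butyl hydroperoxide, CC(C)(C)OO
Why: Weitz–Scheffer nucleophilic epoxidation should attack only the electron-poor enone double bond from the convex face and leave the electron-rich prenyl double bond alone; both new stereocentres are removed again in step 3.

**Step 3**
Reactants: 5 epoxy ketone
Product: 6 (3aS,6aR)-2,2-dimethyl-3a-(3-methylbut-2-en-1-yl)dihydro-4H-cyclopenta[d][1,3]dioxole-4,6(5H)-dione
Conditions: Pd(PPh3)4 (5 mol %), dppe (5 mol %), toluene, 80 °C
Reagents that add atoms: none
Why: Pd(0)-catalysed isomerisation of an α,β-epoxy ketone to a β-diketone (oxidative addition at the Cα–O bond, β-hydride elimination from the C3–H carbinol, reductive elimination) runs under neutral conditions that the ketal, the prenyl group and both stereocentres should tolerate.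

**Step 4**
Reactants: 7 4-methylpent-3-enoic acid
Product: 9 N-methoxy-N-methyl-4-methylpent-3-enamide, via acyl imidazole 8 (not isolated)
Conditions: CDI, CH2Cl2, 0 °C → rt; then MeNHOMe·HCl, rt
Reagents that add atoms: N,O-dimethylhydroxylamine hydrochloride, CNOC.Cl
Why: Carbonyldiimidazole activation and aminolysis (Weinreb amide synthesis) use no base strong enough to move the β,γ-double bond into conjugation.

**Step 5**
Reactants: 6 ketal-bridged 5-prenyl dione; 9 Weinreb amide
Product: 12 (3aS,6aS)-2,2-dimethyl-3a-(3-methylbut-2-en-1-yl)-6a-(4-methylpent-3-enoyl)dihydro-4H-cyclopenta[d][1,3]dioxole-4,6(5H)-dione, via dilithium dianion 10 (not isolated), via lithium hemiaminal adduct 11 (not isolated)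
Conditions: LDA (2.3 equiv), THF–DMPU, −78 → −30 °C; then 9, −78 → −30 °C; cold 1 M HCl quench
Reagents that add atoms: none
Why: LDA should remove first a C2 proton between the carbonyls and then the only other α-proton, that on ring-fusion carbon C4, and dianion 10 should attack the amide through this last-formed, most basic carbon to give chelated adduct 11, which survives until the acid quench and so can suffer neither a second addition nor retro-Claisen cleavage. The closest known reaction type is the γ-acylation of β-diketone dianions (dianion Claisen condensation) combined with the Weinreb ketone synthesis. No ring is closed. The new fully substituted stereocentre C4 is controlled by quaternary C5 through the dioxolane: the fusion can only be cis, so the acyl group must arrive on the face that already carries the prenyl group, whatever configuration C4 had before deprotonation. The step needs γ- over α-carbon attack (secured by the reactivity order of the dianion and by quaternary C5, which leaves one γ-site), C- over O-acylation (secured by the amide electrophile) and no β-elimination of the C5 oxygen (secured by the dioxolane, which holds that C–O bond near the nodal plane of the enolate, and by low temperature).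

**Step 6**
Reactants: 12 acylated dione; 13 3-methylbutanoic acid
Product: 15 (3aS,6aS)-6-hydroxy-2,2-dimethyl-3a-(3-methylbut-2-en-1-yl)-5-(3-methylbutanoyl)-6a-(4-methylpent-3-enoyl)-3a,6a-dihydro-4H-cyclopenta[d][1,3]dioxol-4-one, via enol ester 14 (not isolated)
Conditions: DCC, DMAP (1.2 equiv), CH2Cl2, 0 °C → rt
Reagents that add atoms: none
Why: O-acylation of the enolised 1,3-dione by the carbodiimide-activated acid and DMAP-mediated O-to-C acyl transfer (Steglich-type conditions) should give the 2-acyl-1,3-dione as the thermodynamic sink; C4 and C5 are fully substituted and ketal-bridged, so no stereocentre can change and no C-to-O acyl shift of a free α-hydroxy-β-diketone can occur.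

**Step 7**
Reactants: 15 ketal-bridged triketone
Product: 16 (4S,5S)-3,4,5-trihydroxy-5-(3-methylbut-2-en-1-yl)-2-(3-methylbutanoyl)-4-(4-methylpent-3-enoyl)cyclopent-2-en-1-one
Conditions: 2 M aq. HCl–THF (1:3), 25–40 °C
Reagents that add atoms: none
Why: Acid-catalysed ketal hydrolysis (A1 mechanism) should free the cis-diol without breaking a bond to either stereocentre; dilute aqueous acid near room temperature is chosen so that hydration or cyclisation of the two trisubstituted double bonds stays slower than ketal cleavage.

**Compound list**

1 | (3aS,6aS)-2,2-dimethyl-3a,6a-dihydro-4H-cyclopenta[d][1,3]dioxol-4-one | CC1(C)O[C@H]2C=CC(=O)[C@H]2O1 | starting material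
2 | prenyl bromide (1-bromo-3-methylbut-2-ene) | CC(C)=CCBr | starting material
3 | lithium cross-conjugated enolate of 1 | CC1(C)O[C@H]2C=CC([O-])=C2O1.[Li+] | intermediate
4 | (3aS,6aS)-2,2-dimethyl-3a-(3-methylbut-2-en-1-yl)-3a,6a-dihydro-4H-cyclopenta[d][1,3]dioxol-4-one | CC(C)=CC[C@]12OC(C)(C)O[C@H]1C=CC2=O | intermediate
5 | epoxy ketone of 4, oxirane trans to the dioxolane | CC(C)=CC[C@]12OC(C)(C)O[C@H]1[C@@H]3O[C@@H]3C2=O | intermediate
6 | (3aS,6aR)-2,2-dimethyl-3a-(3-methylbut-2-en-1-yl)dihydro-4H-cyclopenta[d][1,3]dioxole-4,6(5H)-dione | CC(C)=CC[C@]12OC(C)(C)O[C@H]1C(=O)CC2=O | intermediate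
7 | 4-methylpent-3-enoic acid | CC(C)=CCC(=O)O | starting material
8 | 1-(4-methylpent-3-enoyl)imidazole | CC(C)=CCC(=O)n1ccnc1 | intermediate
9 | N-methoxy-N-methyl-4-methylpent-3-enamide | CC(C)=CCC(=O)N(C)OC | intermediate
10 | dilithium dianion of 6 (1,3-dioxidocyclopenta-1,3-diene) | CC(C)=CC[C@]12OC(C)(C)OC1=C([O-])C=C2[O-].[Li+].[Li+] | intermediate
11 | dilithium hemiaminal adduct of 10 and 9 | CC(C)=CC[C@]12OC(C)(C)O[C@@]1(C([O-])(N(C)OC)CC=C(C)C)C(=O)C=C2[O-].[Li+].[Li+] | intermediate
12 | (3aS,6aS)-2,2-dimethyl-3a-(3-methylbut-2-en-1-yl)-6a-(4-methylpent-3-enoyl)dihydro-4H-cyclopenta[d][1,3]dioxole-4,6(5H)-dione | CC(C)=CC[C@]12OC(C)(C)O[C@@]1(C(=O)CC=C(C)C)C(=O)CC2=O | intermediate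
13 | 3-methylbutanoic acid | CC(C)CC(=O)O | starting material
14 | O-(3-methylbutanoyl) enol ester of 12 | CC(C)=CC[C@]12OC(C)(C)O[C@@]1(C(=O)CC=C(C)C)C(OC(=O)CC(C)C)=CC2=O | intermediate
15 | (3aS,6aS)-6-hydroxy-2,2-dimethyl-3a-(3-methylbut-2-en-1-yl)-5-(3-methylbutanoyl)-6a-(4-methylpent-3-enoyl)-3a,6a-dihydro-4H-cyclopenta[d][1,3]dioxol-4-one | CC(C)=CC[C@]12OC(C)(C)O[C@@]1(C(=O)CC=C(C)C)C(O)=C(C(=O)CC(C)C)C2=O | intermediate
16 | (4S,5S)-3,4,5-trihydroxy-5-(3-methylbut-2-en-1-yl)-2-(3-methylbutanoyl)-4-(4-methylpent-3-enoyl)cyclopent-2-en-1-one | CC(C)=CCC(=O)[C@]1(O)C(O)=C(C(=O)CC(C)C)C(=O)[C@]1(O)CC=C(C)C | target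

**Totals**

Total step count: 7. Longest linear sequence: 6 steps (1 → 4 → 5 → 6 → 12 → 15 → 16); step 4 is a one-step side branch.

**Steps most likely to fail**

Step 5. The process that may fail is addition at the congested ring-fusion carbanion: proton transfer from the α-CH2 group of the β,γ-unsaturated amide to the dianion may win, and on warming β-elimination of the C5 oxygen may follow. The fallback sets out from 6 and 7 and comes back at 12. Dione 6 should be silylated (TMSCl, Et3N; then LDA, TMSCl) to the bis(trimethylsilyl) dienol ether F1, a cyclic 1,3-bis(silyloxy)-1,3-diene. Acid 7 should give, with oxalyl chloride and catalytic DMF, 4-methylpent-3-enoyl chloride F2. F1 and F2 in CH2Cl2 at −78 → 20 °C (TMSOTf catalysis if needed) should couple at the diene terminus C4 in a vinylogous Mukaiyama-type acylation, and aqueous work-up should return 12. The face of attack is fixed by the same ring fusion, and no basic carbanion meets the acidic acyl donor.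

Step 7. The process that may fail is ionisation of the ketal: its two oxygens sit on carbons flanked by three carbonyl groups, so cleavage may be slow enough for acid-catalysed hydration or ether-forming cyclisation of the prenyl double bonds to overtake it. The fallback sets out from 4 and comes back at 16; it exchanges the temporary ring for a fluoride-labile one at a stage where the ketal has a single flanking carbonyl. Hydrolysis of 4 (80% aq. AcOH, 50 °C) should give (4S,5S)-4,5-dihydroxy-5-(3-methylbut-2-en-1-yl)cyclopent-2-en-1-one F3. Di-tert-butylsilyl bis(triflate) and 2,6-lutidine should close the di-tert-butylsilylene enone F4, which has the same cis-fused five-membered tether. The route then repeats: t-BuOOH/DBU should give the silylene epoxy ketone F5, Pd(0)/dppe the silylene dione F6, LDA (2.3 equiv) and 9 the silylene acylated dione F7, and 13/DCC/DMAP the silylene triketone F8. HF·pyridine in THF at 0 °C should then release 16 without any Brønsted acid strong enough to protonate the double bonds.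

Step 1. The process that may fail is clean α′-enolate formation: γ-deprotonation at C4, proton exchange and Michael addition of the enolate to unreacted enone may compete with alkylation. The fallback sets out from 1 and comes back at 5; it reverses the order of the first two operations. Epoxidation of 1 (t-BuOOH, Triton B, THF, 0 °C) should give the epoxy ketone F9, which is no Michael acceptor and has a single enolisable position. LDA and prenyl bromide 2 (THF–DMPU, −78 °C) should then alkylate C5 under the same ring-fusion control to give 5.

**Further compounds**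

F1 | step 5 | bis(trimethylsilyl) dienol ether of 6 (ketal-bridged 1,3-bis(trimethylsilyloxy)-5-prenylcyclopenta-1,3-diene) | CC(C)=CC[C@]12OC(C)(C)OC1=C(O[Si](C)(C)C)C=C2O[Si](C)(C)C
F2 | step 5 | 4-methylpent-3-enoyl chloride | CC(C)=CCC(=O)Cl
F3 | step 7 | (4S,5S)-4,5-dihydroxy-5-(3-methylbut-2-en-1-yl)cyclopent-2-en-1-one | CC(C)=CC[C@]1(O)[C@@H](O)C=CC1=O
F4 | step 7 | di-tert-butylsilylene analogue of enone 4 | CC(C)=CC[C@]12O[Si](C(C)(C)C)(C(C)(C)C)O[C@H]1C=CC2=O
F5 | step 7 | di-tert-butylsilylene analogue of epoxy ketone 5 | CC(C)=CC[C@]12O[Si](C(C)(C)C)(C(C)(C)C)O[C@H]1[C@@H]3O[C@@H]3C2=O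
F6 | step 7 | di-tert-butylsilylene analogue of dione 6 | CC(C)=CC[C@]12O[Si](C(C)(C)C)(C(C)(C)C)O[C@H]1C(=O)CC2=O
F7 | step 7 | di-tert-butylsilylene analogue of acylated dione 12 | CC(C)=CC[C@]12O[Si](C(C)(C)C)(C(C)(C)C)O[C@@]1(C(=O)CC=C(C)C)C(=O)CC2=O
F8 | step 7 | di-tert-butylsilylene analogue of triketone 15 | CC(C)=CC[C@]12O[Si](C(C)(C)C)(C(C)(C)C)O[C@@]1(C(=O)CC=C(C)C)C(O)=C(C(=O)CC(C)C)C2=O
F9 | step 1 | epoxy ketone of 1, oxirane trans to the dioxolane | CC1(C)O[C@H]2[C@@H]3O[C@@H]3C(=O)[C@H]2O1
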